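The 6‑oxabicyclo[3.2.1]octane core is an oxolan‑3‑one ring (C1–C7–O6–C5–C8, carbonyl carbon C8, one methyl on each α‑carbon C1 and C5). Its carbocycle C1–C2–C3–C4–C5–C8 is that ketone bridged across both α‑carbons by the three‑carbon strap C2–C3–C4, and the C2 hydroxyl is the oxygen of an aldol.
Key disconnections: C5–C4 (conjugate addition of the oxygen‑bearing α‑carbon to acrolein) and C1–C2 (aldol of the other α‑carbon on the resulting aldehyde), both in one operation from 2,4‑dimethyloxolan‑3‑one, made by C4 methylation of commercial 2‑methyloxolan‑3‑one.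
Later disconnections: aryl ether (Mitsunobu, umbelliferone + E‑allylic diol); E‑trisubstituted alkene (Horner–Wadsworth–Emmons on a methyl ketone); C8 side chain from a C8 aldehyde made by one‑carbon homologation of the C8 ketone.
Ring order and stereocontrol: the oxolanone ring and the coumarin are bought and the carbocycle is the only ring formed (step 2); C5 by a chiral Brønsted acid, C1 by the tether, C8 by aldehyde equilibration, C2 by late hydride delivery from the C8 side.

Key step: step 2

Assumption: the sense of induction of the phosphoric acid cannot be predicted with certainty; the route is written for the enantiomer of the acid that delivers the (5S) series.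
Assumption: the aldol of step 2 is reversible and may give both C2 epimers; the (2R) epimer (hydroxyl anti to C8) is drawn and named from the ketol up to the hydroxy enoate, the (2S) epimer takes the same steps, and both converge at the C2 ketone made in step 10.

Step 1
Reactants: 1 2-methyloxolan-3-one (racemic); 2 iodomethane
Product: 4 2,4-dimethyloxolan-3-one (racemic cis/trans mixture), via lithium enolate 3 (not isolated)
Conditions: LiN(iPr)2, THF, −78 °C; MeI, −78 → −20 °C
Reagents that add atoms: iodomethane, CI
Why: Kinetic enolate alkylation: at −78 °C the hindered amide base should remove a proton from the unhindered C4 methylene and not the tertiary C2–H, the lithium enolate is methylated by SN2 attack on iodomethane, and since both α‑centres stay epimerizable the cis/trans mixture is used as it is.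

Step 2
Reactants: 4 2,4-dimethyloxolan-3-one; 5 acrolein
Product: 7 (1R,2R,5S)-2-hydroxy-1,5-dimethyl-6-oxabicyclo[3.2.1]octan-8-one, via keto aldehyde 6 (not isolated)
Conditions: 3,3′-bis(2,4,6-triisopropylphenyl)-1,1′-binaphthyl-2,2′-diyl hydrogen phosphate (10 mol%, enantiomer giving the (5S) ketol), acrolein (1.5 equiv, slow addition), cyclohexane, 40 °C; then volatiles removed, TsOH·H2O (10 mol%), THF, rt
Reagents that add atoms: acrolein, C=CC=O
Why: Proposed new method: the chiral phosphoric acid should enolize 4 towards the oxygen‑bearing α‑carbon (that enol is a 4,5‑dihydrofuran‑3‑ol whose C=C is conjugated with the ring oxygen), hold the enol OH and the acrolein carbonyl in one hydrogen‑bonded chiral pocket and so join this carbon to the enal β‑carbon (C5–C4) to give keto aldehyde 6, after which C1 is the only enolizable position of the ketone and its acid‑formed enol adds to the tethered aldehyde (C1–C2). The closest known reaction types are the phosphoric‑acid enol catalysis that turns α‑branched cyclic ketones into α‑quaternary ketones with enones or azodicarboxylates, the racemic enamine α,α′‑annulation of cyclic ketones with acrolein to bridged ketols, and the Michael–aldol [3+3] annulation of cyclic β‑keto esters with enals. The carbocycle C1–C2–C3–C4–C5–C8 closes by a 6‑(enolendo)‑exo‑trig aldol, the C1=C8 enol bond lying inside the forming ring and the aldehyde oxygen outside it. C5 is set by the catalyst, which must shield one face of the flat enol, C1 is set by the tether because the three‑carbon strap can only reach the ring face on which it already stands, and C2 is set in the reversible aldol and is not relied on since step 11 sets it again. The step needs C–C bond formation at the oxygen‑bearing and not at the other α‑carbon, which the greater stability of the oxygen‑conjugated enol under equilibrating acid enolization should secure, and it needs face control that is not spoiled by the C4 methyl of 4, which is plausible because that centre epimerizes through the minor enol and disappears in the aldol, while a second addition is excluded because C5 becomes quaternary and the C1 enol is trapped intramolecularly.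

Step 3
Reactants: 7 (1R,2R,5S)-2-hydroxy-1,5-dimethyl-6-oxabicyclo[3.2.1]octan-8-one; 8 tert-butyldimethylsilyl trifluoromethanesulfonate
Product: 9 (1R,2R,5S)-2-[(tert-butyldimethylsilyl)oxy]-1,5-dimethyl-6-oxabicyclo[3.2.1]octan-8-one
Conditions: TBSOTf, 2,6-lutidine, CH2Cl2, −20 → 0 °C
Reagents that add atoms: tert-butyldimethylsilyl trifluoromethanesulfonate, CC(C)(C)[Si](C)(C)OS(=O)(=O)C(F)(F)F
Why: Silyl ether formation with the silyl triflate and a hindered pyridine base should silylate even this neopentyl‑type secondary alcohol under non‑basic conditions that do not trigger retro‑aldol cleavage, and the C8 ketone cannot be silylated because it has no α‑hydrogen.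

Step 4
Reactants: 9 (1R,2R,5S)-2-[(tert-butyldimethylsilyl)oxy]-1,5-dimethyl-6-oxabicyclo[3.2.1]octan-8-one; 10 trimethylsulfonium iodide
Product: 11 (1R,2R,5S,8R)-2-[(tert-butyldimethylsilyl)oxy]-1,5-dimethylspiro[6-oxabicyclo[3.2.1]octane-8,2′-oxirane] (oxirane oxygen on the side of the C2–C4 bridge)
Conditions: Me3S+ I−, n-BuLi, THF, −10 °C; then 9, 0 °C → rt
Reagents that add atoms: trimethylsulfonium iodide (reacting as dimethylsulfonium methylide), C[S+](C)C.[I-]
Why: Corey–Chaykovsky epoxidation: the small unstabilized sulfonium ylide should add irreversibly to the non‑enolizable, angle‑strained bridging ketone from the more open face above the O6–C7 bridge and the betaine closes to the spiro‑epoxide with its CH2 on that face, the new C8 centre being temporary because step 5 removes it.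

Step 5
Reactants: 11 spiro-epoxide
Product: 13 (1R,2R,5S,8R)-2-[(tert-butyldimethylsilyl)oxy]-1,5-dimethyl-6-oxabicyclo[3.2.1]octane-8-carbaldehyde (formyl over the O6–C7 bridge), via 8-epi aldehyde 12 (not isolated)
Conditions: BF3·OEt2 (0.2 equiv), CH2Cl2, −78 → −40 °C; then NaOMe (0.2 equiv), MeOH, rt
Reagents that add atoms: none
Why: Meinwald rearrangement: the Lewis acid should open the epoxide at the tertiary C8 with 1,2‑hydride shift from the CH2 group to give the aldehyde, and methoxide then equilibrates the only acidic position, C8–H, through the exocyclic enolate so that the formyl group settles over the O6–C7 bridge (equatorial on the cyclohexane chair, clear of the syn‑axial groups at C2 and C4), which sets C8 under thermodynamic control.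

Step 6
Reactants: 13 aldehyde; 14 dimethyl (2-oxopropyl)phosphonate
Product: 15 (3E)-4-[(1R,2R,5S,8R)-2-[(tert-butyldimethylsilyl)oxy]-1,5-dimethyl-6-oxabicyclo[3.2.1]octan-8-yl]but-3-en-2-one
Conditions: (MeO)2P(O)CH2COCH3, NaH, THF, 0 → 40 °C
Reagents that add atoms: dimethyl (2-oxopropyl)phosphonate, CC(=O)CP(=O)(OC)OC
Why: Horner–Wadsworth–Emmons olefination with the β‑keto phosphonate anion, which is more nucleophilic than the corresponding phosphorane and therefore suited to the hindered aldehyde, should give the E‑enone, and any base‑induced epimerization at C8 only returns the same thermodynamic configuration.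

Step 7
Reactants: 15 enone
Product: 16 4-[(1R,2R,5S,8R)-2-[(tert-butyldimethylsilyl)oxy]-1,5-dimethyl-6-oxabicyclo[3.2.1]octan-8-yl]butan-2-one
Conditions: H2 (1 atm), Pd/C, EtOAc, rt
Reagents that add atoms: none
Why: Heterogeneous catalytic hydrogenation should saturate the conjugated disubstituted C=C while the ketone, the silyl ether and the bridged ether stay inert, and no stereocentre is touched.

Step 8
Reactants: 16 methyl ketone; 17 triethyl phosphonoacetate
Product: 18 ethyl (2E)-5-[(1R,2R,5S,8R)-2-[(tert-butyldimethylsilyl)oxy]-1,5-dimethyl-6-oxabicyclo[3.2.1]octan-8-yl]-3-methylpent-2-enoate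
Conditions: (EtO)2P(O)CH2CO2Et, NaH, THF, 0 → 60 °C; Z isomer removed by chromatography
Reagents that add atoms: triethyl phosphonoacetate, CCOC(=O)CP(=O)(OCC)OCC
Why: Horner–Wadsworth–Emmons olefination of the methyl ketone with the phosphonoacetate anion should give the trisubstituted enoate with the ester trans to the larger alkyl chain (E) as the main isomer, the minor Z isomer being separable.

Step 9
Reactants: 18 silyl ether enoate
Product: 19 ethyl (2E)-5-[(1R,2R,5S,8R)-2-hydroxy-1,5-dimethyl-6-oxabicyclo[3.2.1]octan-8-yl]-3-methylpent-2-enoate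
Conditions: HF·pyridine, THF, 0 °C → rt
Reagents that add atoms: none
Why: Fluoride‑mediated desilylation driven by the strong Si–F bond should free the C2 hydroxyl, and the enoate and the bridged ether are stable to the buffered fluoride source.

Step 10
Reactants: 19 hydroxy enoate
Product: 20 ethyl (2E)-5-[(1R,5S,8R)-1,5-dimethyl-2-oxo-6-oxabicyclo[3.2.1]octan-8-yl]-3-methylpent-2-enoate
Conditions: Dess–Martin periodinane, CH2Cl2, rt
Reagents that add atoms: none
Why: Dess–Martin oxidation should convert the secondary alcohol of either C2 configuration into the same ketone under neutral conditions, which erases C2 and leaves the quaternary C1, C5 and C8 untouched.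

Step 11
Reactants: 20 keto enoate
Product: 21 (1R,2R,5S,8R)-8-[(3E)-5-hydroxy-3-methylpent-3-en-1-yl]-1,5-dimethyl-6-oxabicyclo[3.2.1]octan-2-ol
Conditions: LiAlH4, Et2O, −20 → 0 °C
Reagents that add atoms: none
Why: Hydride reduction with LiAlH4: hydride should reach the C2 carbonyl from the C8 side (axial attack past C8–H and C4–H) because the opposite face is blocked by the axial C7 methylene on C1, as in the reduction of 2,2‑disubstituted cyclohexanones, so the equatorial (2R) alcohol is set, and the same reagent reduces the enoate by 1,2‑addition to the E‑allylic alcohol.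

Step 12
Reactants: 21 diol; 22 umbelliferone
Product: 23 7-{[(2E)-5-[(1R,2R,5S,8R)-2-hydroxy-1,5-dimethyl-6-oxabicyclo[3.2.1]octan-8-yl]-3-methylpent-2-en-1-yl]oxy}-2H-chromen-2-one (CNP0178104.1)
Conditions: PPh3, iPrO2C–N=N–CO2iPr, THF, 0 °C → rt
Reagents that add atoms: umbelliferone (7-hydroxy-2H-chromen-2-one), Oc1ccc2ccc(=O)oc2c1
Why: Mitsunobu etherification: the unhindered primary allylic alcohol should be activated selectively over the neopentyl‑type secondary C2–OH and be displaced at carbon (SN2) by the acidic phenol of umbelliferone, which keeps the E geometry and gives the target.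

Compound list
1 | 2-methyloxolan-3-one (2-methyltetrahydrofuran-3-one, racemic) | CC1OCCC1=O | starting material
2 | iodomethane | CI | starting material
3 | lithium 2-methyl-2,5-dihydrofuran-3-olate (kinetic enolate) | CC1OCC=C1[O-].[Li+] | intermediate
4 | 2,4-dimethyloxolan-3-one (2,4-dimethyldihydrofuran-3(2H)-one, racemic cis/trans mixture) | CC1COC(C)C1=O | intermediate
5 | acrolein (prop-2-enal) | C=CC=O | starting material
6 | 3-[(2S)-2,4-dimethyl-3-oxooxolan-2-yl]propanal (C4 epimers) | O=CCC[C@]1(C)OCC(C)C1=O | intermediate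
7 | (1R,2R,5S)-2-hydroxy-1,5-dimethyl-6-oxabicyclo[3.2.1]octan-8-one | O=C1[C@]2(C)CO[C@@]1(C)CC[C@H]2O | intermediate
8 | tert-butyldimethylsilyl trifluoromethanesulfonate | CC(C)(C)[Si](C)(C)OS(=O)(=O)C(F)(F)F | starting material
9 | (1R,2R,5S)-2-[(tert-butyldimethylsilyl)oxy]-1,5-dimethyl-6-oxabicyclo[3.2.1]octan-8-one | O=C1[C@]2(C)CO[C@@]1(C)CC[C@H]2O[Si](C)(C)C(C)(C)C | intermediate
10 | trimethylsulfonium iodide | C[S+](C)C.[I-] | starting material
11 | (1R,2R,5S,8R)-2-[(tert-butyldimethylsilyl)oxy]-1,5-dimethylspiro[6-oxabicyclo[3.2.1]octane-8,2′-oxirane] | C1O[C@]12[C@]3(C)CO[C@@]2(C)CC[C@H]3O[Si](C)(C)C(C)(C)C | intermediate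
12 | (1R,2R,5S,8S)-2-[(tert-butyldimethylsilyl)oxy]-1,5-dimethyl-6-oxabicyclo[3.2.1]octane-8-carbaldehyde (formyl over the C2–C4 bridge) | O=C[C@H]1[C@]2(C)CO[C@@]1(C)CC[C@H]2O[Si](C)(C)C(C)(C)C | intermediate
13 | (1R,2R,5S,8R)-2-[(tert-butyldimethylsilyl)oxy]-1,5-dimethyl-6-oxabicyclo[3.2.1]octane-8-carbaldehyde (formyl over the O6–C7 bridge) | O=C[C@@H]1[C@]2(C)CO[C@@]1(C)CC[C@H]2O[Si](C)(C)C(C)(C)C | intermediate
14 | dimethyl (2-oxopropyl)phosphonate | CC(=O)CP(=O)(OC)OC | starting material
15 | (3E)-4-[(1R,2R,5S,8R)-2-[(tert-butyldimethylsilyl)oxy]-1,5-dimethyl-6-oxabicyclo[3.2.1]octan-8-yl]but-3-en-2-one | CC(=O)/C=C/[C@@H]1[C@]2(C)CO[C@@]1(C)CC[C@H]2O[Si](C)(C)C(C)(C)C | intermediate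
16 | 4-[(1R,2R,5S,8R)-2-[(tert-butyldimethylsilyl)oxy]-1,5-dimethyl-6-oxabicyclo[3.2.1]octan-8-yl]butan-2-one | CC(=O)CC[C@@H]1[C@]2(C)CO[C@@]1(C)CC[C@H]2O[Si](C)(C)C(C)(C)C | intermediate
17 | triethyl phosphonoacetate | CCOC(=O)CP(=O)(OCC)OCC | starting material
18 | ethyl (2E)-5-[(1R,2R,5S,8R)-2-[(tert-butyldimethylsilyl)oxy]-1,5-dimethyl-6-oxabicyclo[3.2.1]octan-8-yl]-3-methylpent-2-enoate | CCOC(=O)/C=C(\C)CC[C@@H]1[C@]2(C)CO[C@@]1(C)CC[C@H]2O[Si](C)(C)C(C)(C)C | intermediate
19 | ethyl (2E)-5-[(1R,2R,5S,8R)-2-hydroxy-1,5-dimethyl-6-oxabicyclo[3.2.1]octan-8-yl]-3-methylpent-2-enoate | CCOC(=O)/C=C(\C)CC[C@@H]1[C@]2(C)CO[C@@]1(C)CC[C@H]2O | intermediate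
20 | ethyl (2E)-5-[(1R,5S,8R)-1,5-dimethyl-2-oxo-6-oxabicyclo[3.2.1]octan-8-yl]-3-methylpent-2-enoate | CCOC(=O)/C=C(\C)CC[C@@H]1[C@]2(C)CO[C@@]1(C)CCC2=O | intermediate
21 | (1R,2R,5S,8R)-8-[(3E)-5-hydroxy-3-methylpent-3-en-1-yl]-1,5-dimethyl-6-oxabicyclo[3.2.1]octan-2-ol | C/C(=C\CO)CC[C@@H]1[C@]2(C)CO[C@@]1(C)CC[C@H]2O | intermediate
22 | umbelliferone (7-hydroxy-2H-chromen-2-one) | Oc1ccc2ccc(=O)oc2c1 | starting material
23 | 7-{[(2E)-5-[(1R,2R,5S,8R)-2-hydroxy-1,5-dimethyl-6-oxabicyclo[3.2.1]octan-8-yl]-3-methylpent-2-en-1-yl]oxy}-2H-chromen-2-one | C/C(=C\COc1ccc2ccc(=O)oc2c1)CC[C@@H]1[C@]2(C)CO[C@@]1(C)CC[C@H]2O | target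

Total step count: 12. Longest linear sequence: 12 steps (1 to 23).

Steps most likely to fail

Step 2 (proposed new method). The acid‑bound enol may add too slowly to acrolein so that the enal oligomerizes, the other α‑carbon may be alkylated, or face control at C5 may be weak. The fallback uses auxiliary control and known chemistry and sets out from 4. Condensation with (R)‑1‑phenylethylamine (TsOH cat., toluene, Dean–Stark) gives the chiral imine F1. Its oxygen‑conjugated secondary enamine tautomer adds to methyl acrylate (neat, 40 °C; deracemizing Michael alkylation of chiral imines, the amine enantiomer chosen by analogy with the established sense for 2‑methylcyclohexanone) to give the adduct imine F2. Hydrolysis with aqueous AcOH gives the keto ester F3 and returns the amine, LiAlH4 gives the diol F4, and Swern oxidation gives keto aldehyde 6, where the fallback comes back to the route; 6 is closed to 7 with TsOH as in the second stage of step 2.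

Step 5. Ionization at the angle‑strained bridging carbon may be slow, or may be followed by migration of a ring bond (Wagner–Meerwein shift) instead of hydride, and the Lewis acid may strip the silyl ether. The fallback sets out from 11. Homolytic opening with Cp2TiCl (trivalent titanium, made from Cp2TiCl2 and Zn) in THF with 1,4‑cyclohexadiene as hydrogen‑atom donor passes through the tertiary C8 radical, with no cation, and gives the primary alcohol F5 as a C8 epimer mixture. Dess–Martin oxidation gives aldehydes 12 and 13, and NaOMe/MeOH equilibration brings the material back to the route at 13.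

Step 8. Poor E/Z control in the olefination of the methyl ketone would divert material into the Z series. The fallback sets out from 16. Kinetic enolization of the methyl group (LiN(iPr)2, THF, −78 °C) and trapping with ClP(O)(OEt)2 gives the enol phosphate F6, and elimination with more LiN(iPr)2 gives the terminal alkyne F7. Zirconium‑catalysed carboalumination (AlMe3, Cp2ZrCl2 cat., CH2Cl2) adds methyl and aluminium syn to give the alkenylalane F8, and ClCO2Et converts it into enoate 18 with the E geometry fixed by the syn addition, where the fallback comes back to the route.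

Further compounds
F1 | step 2 | N-[(1R)-1-phenylethyl]-2,4-dimethyloxolan-3-imine (epimer mixture) | CC1COC(C)C1=N[C@H](C)c1ccccc1
F2 | step 2 | methyl 3-[(2S)-2,4-dimethyl-3-{[(1R)-1-phenylethyl]imino}oxolan-2-yl]propanoate | COC(=O)CC[C@]1(C)OCC(C)C1=N[C@H](C)c1ccccc1
F3 | step 2 | methyl 3-[(2S)-2,4-dimethyl-3-oxooxolan-2-yl]propanoate (C4 epimers) | COC(=O)CC[C@]1(C)OCC(C)C1=O
F4 | step 2 | (2S)-2-(3-hydroxypropyl)-2,4-dimethyloxolan-3-ol (diastereomer mixture) | OCCC[C@]1(C)OCC(C)C1O
F5 | step 5 | [(1R,2R,5S)-2-[(tert-butyldimethylsilyl)oxy]-1,5-dimethyl-6-oxabicyclo[3.2.1]octan-8-yl]methanol (C8 epimers) | OCC1[C@]2(C)CO[C@@]1(C)CC[C@H]2O[Si](C)(C)C(C)(C)C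
F6 | step 8 | 4-[(1R,2R,5S,8R)-2-[(tert-butyldimethylsilyl)oxy]-1,5-dimethyl-6-oxabicyclo[3.2.1]octan-8-yl]but-1-en-2-yl diethyl phosphate | C=C(CC[C@@H]1[C@]2(C)CO[C@@]1(C)CC[C@H]2O[Si](C)(C)C(C)(C)C)OP(=O)(OCC)OCC
F7 | step 8 | {[(1R,2R,5S,8R)-8-(but-3-yn-1-yl)-1,5-dimethyl-6-oxabicyclo[3.2.1]octan-2-yl]oxy}(tert-butyl)dimethylsilane | C#CCC[C@@H]1[C@]2(C)CO[C@@]1(C)CC[C@H]2O[Si](C)(C)C(C)(C)C
F8 | step 8 | dimethyl{(1E)-2-methyl-4-[(1R,2R,5S,8R)-2-[(tert-butyldimethylsilyl)oxy]-1,5-dimethyl-6-oxabicyclo[3.2.1]octan-8-yl]but-1-en-1-yl}alane | C[Al](C)/C=C(\C)CC[C@@H]1[C@]2(C)CO[C@@]1(C)CC[C@H]2O[Si](C)(C)C(C)(C)C
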